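**Retrosynthetic overview**

1. Each half is numbered as a quinolizidin-2-one: C1 (tether-bearing CH), C2 (ketone), C3 (CHMe), C4, N5, C6–C9, C9a; tether carbons run t1 (on C9) to t5 (on C1 of the other half), giving the 16-membered ring. The route rests on one feature: ring 2 (N5, C6, C7, C8, C9, C9a) without N5 is a cyclopentane C6–C7–C8–C9–C9a cis-fused to the macrocycle at C9–C9a, and N5 is already tied to C9a through C4–C3–C2–C1, so N5 can be slipped into the C6–C9a bond of a cyclopentanone.
2. Key disconnection: both N5–C9a bonds, back to bis-nitrone 24 (C6=N5 oxide inside a seven-membered ring), made from bis-cyclopentanone 22 carrying protected N-hydroxylamine arms on C4.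
3. The cis C9/C9a pairs of 22 go back to macrocyclic bis-enone 16 (enantioselective carbonyl reduction, then hydroxyl-directed hydrogenation). 16 is the head-to-tail cyclodimer of enol triflate 13 (hydroboration and sp3–sp2 cross-coupling forming C9–t1).
4. 13 comes from cyclopentane-1,3-dione and allylic alcohol 9 by O-alkylation and Claisen rearrangement (C9a–C1 bond, C1 set by chirality transfer). 9 is built from the (S)-Roche ester, which supplies C2–C4 and the C3 methyl.
5. Ring order: cyclopentane rings (bought) → 16-membered ring (step 11) → seven-membered nitrone rings (step 17) → rings 1 and 2 of both quinolizidines (step 18). The C2 ketals are carried from step 4 to step 20.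

Key step: step 18

Assumption: the equatorial C1 and C3 configurations of the target are taken to be the thermodynamically preferred ones of each 2-quinolizidinone, so the closing base treatment converges on the target.

**Route**

Step 1
Reactants: 1 methyl (S)-3-hydroxy-2-methylpropanoate
Product: 2 methyl (S)-3-[(tert-butyldiphenylsilyl)oxy]-2-methylpropanoate
Conditions: TBDPSCl, imidazole, CH2Cl2, 0 °C→rt
Reagents that add atoms: tert-butyl(chloro)diphenylsilane, CC(C)(C)[Si](Cl)(c1ccccc1)c1ccccc1
Why: Silyl ether formation on a primary alcohol is routine and does not touch the C3 stereocentre, which comes from the chiral pool.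

Step 2
Reactants: 2 methyl (S)-3-[(tert-butyldiphenylsilyl)oxy]-2-methylpropanoate
Product: 3 (S)-3-[(tert-butyldiphenylsilyl)oxy]-N-methoxy-N,2-dimethylpropanamide
Conditions: MeNH(OMe)·HCl, iPrMgCl, THF, −20→0 °C
Reagents that add atoms: N,O-dimethylhydroxylamine hydrochloride, CNOC.Cl
Why: Ester aminolysis by the magnesium amide (Weinreb amide formation) is fast at low temperature, which keeps the enolisable C3 centre intact.

Step 3
Reactants: 3 (S)-3-[(tert-butyldiphenylsilyl)oxy]-N-methoxy-N,2-dimethylpropanamide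
Product: 4 (S)-5-[(tert-butyldiphenylsilyl)oxy]-4-methyl-1-(trimethylsilyl)pent-1-yn-3-one
Conditions: TMSC≡CH, n-BuLi, THF, −78 °C; then 3, −78→0 °C; aq. NH4Cl
Reagents that add atoms: ethynyltrimethylsilane, C#C[Si](C)(C)C
Why: Weinreb ketone synthesis stops after one acetylide addition and releases the ynone (C2 carbonyl, future C1 and t5 as the alkyne) only on work-up, so over-addition and C3 epimerisation are not expected.

Step 4
Reactants: 4 (S)-5-[(tert-butyldiphenylsilyl)oxy]-4-methyl-1-(trimethylsilyl)pent-1-yn-3-one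
Product: 5 ethylene ketal of 4
Conditions: (TMSOCH2)2, TMSOTf (cat.), CH2Cl2, −78→−20 °C
Reagents that add atoms: 1,2-bis(trimethylsilyloxy)ethane, C[Si](C)(C)OCCO[Si](C)(C)C
Why: Noyori ketalisation under aprotic low-temperature conditions masks the still unhindered C2 carbonyl without enolising C3, which is far easier here than after C1 has become branched.

Step 5
Reactants: 5 ethylene ketal of 4
Product: 7 ynal 3-(2-substituted-1,3-dioxolan-2-yl)prop-2-ynal, via lithium acetylide 6 (not isolated)
Conditions: MeLi·LiBr, THF, 0 °C→rt; then DMF, −78→0 °C; inverse quench into aq. KH2PO4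
Reagents that add atoms: N,N-dimethylformamide, CN(C)C=O
Why: Desilylative lithiation of the silylalkyne and formylation of the acetylide with DMF (Bouveault-type formylation) add carbon t4 as the aldehyde; the buffered inverse quench keeps the liberated dimethylamine from adding to the ynal.

Step 6
Reactants: 7 ynal 3-(2-substituted-1,3-dioxolan-2-yl)prop-2-ynal
Product: 8 (R)-propargylic homoallylic alcohol
Conditions: allylSnBu3, (R)-BINOL (20 mol%), Ti(OiPr)4 (10 mol%), 4 Å MS, CH2Cl2, −20 °C; aq. NaHCO3, KF
Reagents that add atoms: allyltributylstannane, C=CC[Sn](CCCC)(CCCC)CCCC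
Why: Keck asymmetric allylation adds t3–t1 under control of the chiral titanium–BINOL Lewis acid, which should set the carbinol carbon t4 as R (the enantiomer needed for step 9); the C3 centre is too remote to interfere.

Step 7
Reactants: 8 (R)-propargylic homoallylic alcohol
Product: 9 (R,E)-allylic alcohol
Conditions: NaAlH2(OCH2CH2OMe)2, THF, −20→0 °C; aq. potassium sodium tartrate (KNaC4H4O6)
Reagents that add atoms: none
Why: Hydroxyl-directed trans-hydroalumination of the propargylic alcohol followed by protonolysis gives only the E t5=C1 alkene; the low temperature guards against elimination toward the ketal, and the terminal alkene is inert.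

Step 8
Reactants: 9 (R,E)-allylic alcohol; 10 cyclopentane-1,3-dione
Product: 11 (S,E)-allyl enol ether (3-alkoxycyclopent-2-enone)
Conditions: PPh3, DIAD, THF, 0 °C→rt
Reagents that add atoms: none
Why: Mitsunobu O-alkylation of the acidic 1,3-dione gives the vinylogous ester with inversion at t4 (R to S); SN2' attack at C1 is blocked by the neighbouring ketal carbon.

Step 9
Reactants: 11 (S,E)-allyl enol ether (3-alkoxycyclopent-2-enone)
Product: 12 2-substituted cyclopentane-1,3-dione (enol form) with C1 (R)
Conditions: degassed o-xylene, BHT, 150 °C (sealed tube)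
Reagents that add atoms: none
Why: Claisen rearrangement of the allyl enol ether of a cyclic 1,3-dione through a chair transition state with the t3 chain equatorial forms the C9a–C1 bond, transfers the t4 configuration to C1 (R) and leaves an E t5=t4 alkene.

Step 10
Reactants: 12 2-substituted cyclopentane-1,3-dione (enol form) with C1 (R)
Product: 13 enol triflate (3-triflyloxy-2-substituted cyclopent-2-enone)
Conditions: Tf2O, Et3N, CH2Cl2, −78 °C
Reagents that add atoms: trifluoromethanesulfonic anhydride, O=S(=O)(OS(=O)(=O)C(F)(F)F)C(F)(F)F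
Why: O-Sulfonylation of the symmetrical enolised dione can give only one vinylogous acyl triflate and marks C9 as the coupling carbon.

Step 11
Reactants: 13 enol triflate (two molecules)
Product: 16 macrocyclic bis-enone (16-membered head-to-tail dimer), via alkylborane 14 (not isolated), via open-chain dimer 15 (not isolated)
Conditions: 9-BBN, THF, 0 °C→rt; then slow addition to PdCl2(dppf), AsPh3, Cs2CO3, DMF/THF/H2O, 50 °C, ≤5 mM
Reagents that add atoms: none
Why: Anti-Markovnikov hydroboration of the only monosubstituted alkene and B-alkyl Suzuki–Miyaura coupling with the enol triflate form both C9–t1 bonds; borane and triflate can pair only head to tail, and the E t5=t4 alkene rules out the eight-membered intramolecular coupling, so the open-chain dimer closes to the 16-membered ring.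

Step 12
Reactants: 16 macrocyclic bis-enone (16-membered head-to-tail dimer)
Product: 17 macrocyclic bis-enone diol
Conditions: Bu4NF, AcOH, THF, rt
Reagents that add atoms: none
Why: Fluoride desilylation buffered with acetic acid frees both primary C4 alcohols without touching the ketals or isomerising the enones.

Step 13
Reactants: 17 macrocyclic bis-enone diol; 18 tert-butyl N-[(tert-butoxycarbonyl)oxy]carbamate (two equivalents)
Product: 19 macrocyclic bis-enone with an N(Boc)OBoc group on each C4
Conditions: PPh3, DIAD, THF, 0 °C→rt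
Reagents that add atoms: none
Why: Mitsunobu N-alkylation of the acidic N–H of the bis-Boc hydroxylamine by the primary C4 alcohols installs both protected N5 atoms; no stereocentre is involved.

Step 14
Reactants: 19 macrocyclic bis-enone with an N(Boc)OBoc group on each C4
Product: 20 macrocyclic bis-(S)-cyclopent-2-enol
Conditions: (R)-2-methyl-CBS-oxazaborolidine [(R)-1-methyl-3,3-diphenyltetrahydro-1H,3H-pyrrolo[1,2-c][1,3,2]oxazaborole], catecholborane, toluene, −78 °C; MeOH, pH 7 buffer
Reagents that add atoms: none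
Why: Corey–Bakshi–Shibata reduction, with the tetrasubstituted alkene side as the large group, should give the S carbinol at each C6 under reagent control; catecholborane at −78 °C leaves the tether alkenes and the carbamates alone.

Step 15
Reactants: 20 macrocyclic bis-(S)-cyclopent-2-enol
Product: 21 saturated macrocyclic bis-cyclopentanol (C6 S, C9 S, C9a R in each half)
Conditions: H2 (20 bar), [Ir(cod)(PCy3)(py)]PF6 (15 mol%), CH2Cl2, rt
Reagents that add atoms: none
Why: Hydroxyl-directed homogeneous hydrogenation delivers both hydrogens to the tetrasubstituted C9=C9a bond from the face of the C6 hydroxyl, which sets C9 (S) and C9a (R) cis to each other in each ring; the two E tether alkenes are saturated in the same operation.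

Step 16
Reactants: 21 saturated macrocyclic bis-cyclopentanol (C6 S, C9 S, C9a R in each half)
Product: 22 macrocyclic bis-cyclopentanone with cis C9/C9a
Conditions: Dess–Martin periodinane, NaHCO3, CH2Cl2, 0 °C→rt
Reagents that add atoms: none
Why: Buffered hypervalent-iodine oxidation of the secondary alcohols returns the C6 ketones under non-enolising conditions, so the cis C9/C9a relationship next to the new carbonyl is kept.

Step 17
Reactants: 22 macrocyclic bis-cyclopentanone with cis C9/C9a
Product: 24 macrocyclic bis-nitrone bis-ketal, via bis-hydroxylamine 23 (not isolated)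
Conditions: anhydrous TFA/CH2Cl2 (1:4), 0 °C, short contact; cold aq. NaHCO3; then 4 Å MS, CH2Cl2, rt→40 °C
Reagents that add atoms: none
Why: Acidolysis removes all four Boc groups and, after neutralisation, each N-alkylhydroxylamine condenses with the C6 ketone of its own ring (intramolecular nitrone formation closing the seven-membered ring, helped by the quaternary ketal carbon in the chain); short cold acid contact and neutral dehydration are chosen to spare the C9a centre.

Step 18
Reactants: 24 macrocyclic bis-nitrone bis-ketal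
Product: 26 macrocyclic bis(quinolizidin-6-one) bis-ketal, via bis-oxaziridine 25 (not isolated)
Conditions: hν (254 nm, quartz), degassed MeCN, ca. 5 mM, rt
Reagents that add atoms: none
Why: Excitation of each ketonitrone closes the C6–O bond to the ring-fused oxaziridine 25, and further irradiation breaks the weak N–O bond while the C–C bond anti to the nitrogen lone pair shifts from C6 to N5, leaving C6 as the lactam carbonyl. The closest known reaction type is the photochemical nitrone–oxaziridine–lactam rearrangement of cyclic nitrones made by intramolecular condensation, the photochemical counterpart of an intramolecular Schmidt reaction. Neither ring is closed end to end: ring 2 arises by 1,2-shift ring expansion of the cyclopentane (N5 inserted between C6 and C9a) and ring 1 by the matching contraction of the seven-membered nitrone ring, so no exo or endo preference has to be met. No stereocentre is created; C9a migrates with retention, so the cis C9/C9a relationship from step 15 is carried over, and C1 and C3 are untouched under the neutral conditions. The selectivity needed is migration of C9a and not C7; it is secured because C4 and C9a both belong to the seven-membered ring and are therefore cis on the oxaziridine, which places the lone pair anti to the C6–C9a bond in either oxaziridine diastereomer. Dilute degassed solution and close monitoring limit secondary photolysis of the lactam.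

Step 19
Reactants: 26 macrocyclic bis(quinolizidin-6-one) bis-ketal
Product: 27 macrocyclic bis-quinolizidine bis-ketal
Conditions: LiAlH4, THF, reflux; aqueous NaOH work-up
Reagents that add atoms: none
Why: Hydride reduction of the two tertiary lactams to tertiary amines turns C6 into CH2 and completes both quinolizidines; the dioxolanes are inert to the reagent.

Step 20
Reactants: 27 macrocyclic bis-quinolizidine bis-ketal
Product: 28 target CNP0268544.6
Conditions: 3 M HCl, THF, 60 °C; then K2CO3, MeOH, rt
Reagents that add atoms: water, O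
Why: Acid-catalysed ketal hydrolysis frees the C2 ketones, and mild base then equilibrates the enolisable C1 and C3 centres to the diequatorial arrangement, which is the one already installed, so any epimer formed along the way converges on the target.

**Compound list**

1 | methyl (S)-3-hydroxy-2-methylpropanoate | COC(=O)[C@@H](C)CO | starting material
2 | methyl (S)-3-[(tert-butyldiphenylsilyl)oxy]-2-methylpropanoate | COC(=O)[C@@H](C)CO[Si](c1ccccc1)(c1ccccc1)C(C)(C)C | intermediate
3 | (S)-3-[(tert-butyldiphenylsilyl)oxy]-N-methoxy-N,2-dimethylpropanamide | CON(C)C(=O)[C@@H](C)CO[Si](c1ccccc1)(c1ccccc1)C(C)(C)C | intermediate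
4 | (S)-5-[(tert-butyldiphenylsilyl)oxy]-4-methyl-1-(trimethylsilyl)pent-1-yn-3-one | C[Si](C)(C)C#CC(=O)[C@@H](C)CO[Si](c1ccccc1)(c1ccccc1)C(C)(C)C | intermediate
5 | ethylene ketal of 4: 2-[(S)-1-((tert-butyldiphenylsilyl)oxy)propan-2-yl]-2-[(trimethylsilyl)ethynyl]-1,3-dioxolane | C[Si](C)(C)C#CC1(OCCO1)[C@@H](C)CO[Si](c2ccccc2)(c2ccccc2)C(C)(C)C | intermediate
6 | lithium acetylide: {2-[(S)-1-((tert-butyldiphenylsilyl)oxy)propan-2-yl]-1,3-dioxolan-2-yl}ethynyllithium | [Li]C#CC1(OCCO1)[C@@H](C)CO[Si](c2ccccc2)(c2ccccc2)C(C)(C)C | intermediate (not isolated)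
7 | ynal: 3-{2-[(S)-1-((tert-butyldiphenylsilyl)oxy)propan-2-yl]-1,3-dioxolan-2-yl}prop-2-ynal | O=CC#CC1(OCCO1)[C@@H](C)CO[Si](c2ccccc2)(c2ccccc2)C(C)(C)C | intermediate
8 | (R)-1-{2-[(S)-1-((tert-butyldiphenylsilyl)oxy)propan-2-yl]-1,3-dioxolan-2-yl}hex-5-en-1-yn-3-ol | C=CC[C@@H](O)C#CC1(OCCO1)[C@@H](C)CO[Si](c2ccccc2)(c2ccccc2)C(C)(C)C | intermediate
9 | (R,E)-1-{2-[(S)-1-((tert-butyldiphenylsilyl)oxy)propan-2-yl]-1,3-dioxolan-2-yl}hexa-1,5-dien-3-ol | C=CC[C@@H](O)/C=C/C1(OCCO1)[C@@H](C)CO[Si](c2ccccc2)(c2ccccc2)C(C)(C)C | intermediate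
10 | cyclopentane-1,3-dione | O=C1CCC(=O)C1 | starting material
11 | 3-{[(S,E)-1-{2-[(S)-1-((tert-butyldiphenylsilyl)oxy)propan-2-yl]-1,3-dioxolan-2-yl}hexa-1,5-dien-3-yl]oxy}cyclopent-2-en-1-one | O=C1C=C(O[C@@H](CC=C)/C=C/C2(OCCO2)[C@@H](C)CO[Si](c3ccccc3)(c3ccccc3)C(C)(C)C)CC1 | intermediate
12 | 3-hydroxy-2-[(R,E)-1-{2-[(S)-1-((tert-butyldiphenylsilyl)oxy)propan-2-yl]-1,3-dioxolan-2-yl}hexa-2,5-dien-1-yl]cyclopent-2-en-1-one (enol form of the 2-substituted 1,3-dione) | O=C1CCC(O)=C1[C@@H](/C=C/CC=C)C2(OCCO2)[C@@H](C)CO[Si](c3ccccc3)(c3ccccc3)C(C)(C)C | intermediate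
13 | 3-oxo-2-[(R,E)-1-{2-[(S)-1-((tert-butyldiphenylsilyl)oxy)propan-2-yl]-1,3-dioxolan-2-yl}hexa-2,5-dien-1-yl]cyclopent-1-en-1-yl trifluoromethanesulfonate | O=C1CCC(OS(=O)(=O)C(F)(F)F)=C1[C@@H](/C=C/CC=C)C2(OCCO2)[C@@H](C)CO[Si](c3ccccc3)(c3ccccc3)C(C)(C)C | intermediate
14 | alkylborane: 13 with the terminal CH=CH2 converted to CH2CH2–(9-borabicyclo[3.3.1]nonan-9-yl) | O=C1CCC(OS(=O)(=O)C(F)(F)F)=C1[C@@H](/C=C/CCCB4C5CCCC4CCC5)C2(OCCO2)[C@@H](C)CO[Si](c3ccccc3)(c3ccccc3)C(C)(C)C | intermediate (not isolated)
15 | open-chain head-to-tail dimer: one ring still the enol triflate, its C1 chain joined through t1 to C9 of the second (enone) ring, whose own C1 chain ends in the 9-BBN borane | O=C1CCC(OS(=O)(=O)C(F)(F)F)=C1[C@H](C3(OCCO3)[C@@H](C)CO[Si](c6ccccc6)(c6ccccc6)C(C)(C)C)/C=C/CCCC4=C([C@H](C5(OCCO5)[C@@H](C)CO[Si](c7ccccc7)(c7ccccc7)C(C)(C)C)/C=C/CCCB8C9CCCC8CCC9)C(=O)CC4 | intermediate (not isolated)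
16 | C2-symmetric 16-membered bis(cyclopent-2-enone): in each half C9 carries t1 and C9a carries C1 (R), which bears the 2-[(S)-1-((tert-butyldiphenylsilyl)oxy)propan-2-yl]-1,3-dioxolan-2-yl group and the E t5=t4 alkene of the tether to C9 of the other half | O=C1CCC2=C1[C@H](C3(OCCO3)[C@@H](C)CO[Si](c6ccccc6)(c6ccccc6)C(C)(C)C)/C=C/CCCC4=C([C@H](C5(OCCO5)[C@@H](C)CO[Si](c7ccccc7)(c7ccccc7)C(C)(C)C)/C=C/CCC2)C(=O)CC4 | intermediate
17 | diol of 16 (both C4 hydroxyls free) | O=C1CCC2=C1[C@H](C3(OCCO3)[C@@H](C)CO)/C=C/CCCC4=C([C@H](C5(OCCO5)[C@@H](C)CO)/C=C/CCC2)C(=O)CC4 | intermediate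
18 | tert-butyl N-[(tert-butoxycarbonyl)oxy]carbamate (N,O-bis-Boc-hydroxylamine) | CC(C)(C)OC(=O)NOC(=O)OC(C)(C)C | starting material
19 | macrocyclic bis-enone with N(Boc)OBoc on each C4 | O=C1CCC2=C1[C@H](C3(OCCO3)[C@@H](C)CN(OC(=O)OC(C)(C)C)C(=O)OC(C)(C)C)/C=C/CCCC4=C([C@H](C5(OCCO5)[C@@H](C)CN(OC(=O)OC(C)(C)C)C(=O)OC(C)(C)C)/C=C/CCC2)C(=O)CC4 | intermediate
20 | macrocyclic bis-cyclopent-2-enol, C6 (S) in each half | O[C@H]1CCC2=C1[C@H](C3(OCCO3)[C@@H](C)CN(OC(=O)OC(C)(C)C)C(=O)OC(C)(C)C)/C=C/CCCC4=C([C@H](C5(OCCO5)[C@@H](C)CN(OC(=O)OC(C)(C)C)C(=O)OC(C)(C)C)/C=C/CCC2)[C@@H](O)CC4 | intermediate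
21 | saturated macrocyclic bis-cyclopentanol: C6 (S) hydroxyl trans to the cis substituents on C9 (S) and C9a (R); C1 (R), C3 (S); pentamethylene tethers | O[C@H]1CC[C@H]2[C@@H]1[C@H](C3(OCCO3)[C@@H](C)CN(OC(=O)OC(C)(C)C)C(=O)OC(C)(C)C)CCCCC[C@H]4CC[C@H](O)[C@H]4[C@H](C5(OCCO5)[C@@H](C)CN(OC(=O)OC(C)(C)C)C(=O)OC(C)(C)C)CCCCC2 | intermediate
22 | macrocyclic bis-cyclopentanone, cis at C9 (S)/C9a (R), N(Boc)OBoc on each C4 | O=C1CC[C@H]2[C@@H]1[C@H](C3(OCCO3)[C@@H](C)CN(OC(=O)OC(C)(C)C)C(=O)OC(C)(C)C)CCCCC[C@H]4CCC(=O)[C@H]4[C@H](C5(OCCO5)[C@@H](C)CN(OC(=O)OC(C)(C)C)C(=O)OC(C)(C)C)CCCCC2 | intermediate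
23 | macrocyclic bis-cyclopentanone with a free NHOH on each C4 | O=C1CC[C@H]2[C@@H]1[C@H](C3(OCCO3)[C@@H](C)CNO)CCCCC[C@H]4CCC(=O)[C@H]4[C@H](C5(OCCO5)[C@@H](C)CNO)CCCCC2 | intermediate (not isolated)
24 | macrocyclic bis(cyclic nitrone) bis-ketal (C6=N5 oxide in a seven-membered ring fused to each cyclopentane) | C[C@H]1C[N+]([O-])=C2CC[C@@H]3CCCCC[C@H]4C6(OCCO6)[C@@H](C)C[N+]([O-])=C5CC[C@H](CCCCC[C@@H](C17OCCO7)[C@@H]32)[C@H]45 | intermediate (key-step precursor)
25 | bis-oxaziridine (N5–O–C6 three-membered rings; expected as a mixture at the oxaziridine carbon and nitrogen, other centres as in 24) | C[C@H]1CN8OC82CC[C@@H]3CCCCC[C@H]4C6(OCCO6)[C@@H](C)CN9OC95CC[C@H](CCCCC[C@@H](C17OCCO7)[C@@H]32)[C@H]45 | intermediate (not isolated)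
26 | macrocyclic bis(quinolizidin-6-one) bis-ketal | C[C@H]1CN2C(=O)CC[C@@H]3CCCCC[C@H]4C6(OCCO6)[C@@H](C)CN5C(=O)CC[C@H](CCCCC[C@@H](C17OCCO7)[C@@H]32)[C@H]45 | intermediate (key-step product)
27 | macrocyclic bis-quinolizidine bis(ethylene ketal) | C[C@H]1CN2CCC[C@@H]3CCCCC[C@H]4C6(OCCO6)[C@@H](C)CN5CCC[C@H](CCCCC[C@@H](C17OCCO7)[C@@H]32)[C@H]45 | intermediate
28 | CNP0268544.6, macrocyclic bis(quinolizidin-2-one), (1R,3S,9S,9aR) in each half | C[C@H]1CN2CCC[C@@H]3CCCCC[C@H]4C(=O)[C@@H](C)CN5CCC[C@H](CCCCC[C@@H](C1=O)[C@@H]32)[C@H]45 | target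

**Totals**

Total step count: 20. Longest linear sequence: 20 steps (from 1).

**Steps most likely to fail**

Step 11. Ring closure of the open-chain dimer may lose to chain growth, and some borane may reduce a ring carbonyl instead of adding to the alkene. The fallback sets out from 12 and 13 and comes back at 15, then 16; the two couplings are done one after the other. Dione 12 is O-methylated (TMSCHN2, MeOH/toluene) to the methyl vinylogous ester F1, which has no ketone that 9-BBN could reduce. Hydroboration gives alkylborane F2, which is coupled (PdCl2(dppf), AsPh3, Cs2CO3) with one equivalent of triflate 13 to the open-chain dimer F3, still carrying one terminal alkene and one vinylogous ester. Dilute aqueous HCl in THF hydrolyses the vinylogous ester to dione F4 (the hindered C2 dioxolanes react far more slowly), and Tf2O/Et3N gives triflate F5. Hydroboration of its single terminal alkene gives 15, which is closed to 16 by syringe-pump addition to the palladium catalyst, so only the ring closure remains to be optimised.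

Step 18. Irradiation may divert the oxaziridine to other paths: N–O homolysis with loss of oxygen to the imine, shift of C7 instead of C9a, or secondary photolysis of the lactam. The fallback sets out from 24 and comes back at 26, using a polar, non-photochemical rearrangement of the same nitrone. O-Sulfonylation with TsCl/pyridine in CH2Cl2 at 0 °C gives the bis(N-tosyloxyiminium) salt F6. Aqueous NaHCO3/THF then adds water at C6 and triggers the Beckmann-type 1,2-shift to nitrogen with loss of tosylate (the known sulfonyl-chloride-induced nitrone-to-amide rearrangement). The more substituted C9a is the better migrating group and again moves with retention, giving 26.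

Step 17. Acid contact during carbamate cleavage may epimerise C9a from cis to trans, and the seven-membered condensation may be slow enough for intermolecular condensation to compete. The fallback sets out from 17 and comes back at 23, then 24; nitrogen is carried as a nitro group and the hydroxylamine is generated by near-neutral reduction. Diol 17 is converted (I2, PPh3, imidazole) to the bis-iodide F7 and with AgNO2 in Et2O to the bis-nitro bis-enone F8. Reduction with (R)-2-methyl-CBS-oxazaborolidine/catecholborane (bis-nitro bis-cyclopentenol F9), directed hydrogenation with [Ir(cod)(PCy3)(py)]PF6 (saturated bis-nitro diol F10) and Dess–Martin oxidation (bis-nitro diketone F11) follow as in steps 14–16. Zn dust and aqueous NH4Cl in EtOH at 0 °C reduce each nitro group to the N-alkylhydroxylamine 23, which condenses over 4 Å sieves to 24 without any acid treatment of the cis-ketone.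

**Further compounds**

F1 | step 11 | methyl vinylogous ester of 12: 3-methoxy-2-substituted cyclopent-2-en-1-one | O=C1CCC(OC)=C1[C@@H](/C=C/CC=C)C2(OCCO2)[C@@H](C)CO[Si](c3ccccc3)(c3ccccc3)C(C)(C)C
F2 | step 11 | alkylborane from F1 (terminal CH=CH2 converted to CH2CH2–9-BBN) | O=C1CCC(OC)=C1[C@@H](/C=C/CCCB4C5CCCC4CCC5)C2(OCCO2)[C@@H](C)CO[Si](c3ccccc3)(c3ccccc3)C(C)(C)C
F3 | step 11 | open-chain dimer: methyl vinylogous ester ring joined through t1 to C9 of an enone ring that keeps its terminal alkene | O=C1CCC(OC)=C1[C@H](C3(OCCO3)[C@@H](C)CO[Si](c6ccccc6)(c6ccccc6)C(C)(C)C)/C=C/CCCC4=C([C@H](C5(OCCO5)[C@@H](C)CO[Si](c7ccccc7)(c7ccccc7)C(C)(C)C)/C=C/CC=C)C(=O)CC4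
F4 | step 11 | open-chain dimer with the vinylogous ester hydrolysed to the enolised 1,3-dione | O=C1CCC(O)=C1[C@H](C3(OCCO3)[C@@H](C)CO[Si](c6ccccc6)(c6ccccc6)C(C)(C)C)/C=C/CCCC4=C([C@H](C5(OCCO5)[C@@H](C)CO[Si](c7ccccc7)(c7ccccc7)C(C)(C)C)/C=C/CC=C)C(=O)CC4
F5 | step 11 | open-chain dimer enol triflate | O=C1CCC(OS(=O)(=O)C(F)(F)F)=C1[C@H](C3(OCCO3)[C@@H](C)CO[Si](c6ccccc6)(c6ccccc6)C(C)(C)C)/C=C/CCCC4=C([C@H](C5(OCCO5)[C@@H](C)CO[Si](c7ccccc7)(c7ccccc7)C(C)(C)C)/C=C/CC=C)C(=O)CC4
F6 | step 18 | bis(N-tosyloxyiminium) dichloride from 24 | C[C@H]1C[N+](OS(=O)(=O)c8ccc(C)cc8)=C2CC[C@@H]3CCCCC[C@H]4C6(OCCO6)[C@@H](C)C[N+](OS(=O)(=O)c9ccc(C)cc9)=C5CC[C@H](CCCCC[C@@H](C17OCCO7)[C@@H]32)[C@H]45.[Cl-].[Cl-]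
F7 | step 17 | macrocyclic bis-enone bis-iodide (C4–I, configuration unchanged) | O=C1CCC2=C1[C@H](C3(OCCO3)[C@@H](C)CI)/C=C/CCCC4=C([C@H](C5(OCCO5)[C@@H](C)CI)/C=C/CCC2)C(=O)CC4
F8 | step 17 | macrocyclic bis-enone with a nitro group on each C4 | O=C1CCC2=C1[C@H](C3(OCCO3)[C@@H](C)C[N+](=O)[O-])/C=C/CCCC4=C([C@H](C5(OCCO5)[C@@H](C)C[N+](=O)[O-])/C=C/CCC2)C(=O)CC4
F9 | step 17 | bis-nitro macrocyclic bis-cyclopent-2-enol, C6 (S) | O[C@H]1CCC2=C1[C@H](C3(OCCO3)[C@@H](C)C[N+](=O)[O-])/C=C/CCCC4=C([C@H](C5(OCCO5)[C@@H](C)C[N+](=O)[O-])/C=C/CCC2)[C@@H](O)CC4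
F10 | step 17 | bis-nitro saturated macrocyclic bis-cyclopentanol | O[C@H]1CC[C@H]2[C@@H]1[C@H](C3(OCCO3)[C@@H](C)C[N+](=O)[O-])CCCCC[C@H]4CC[C@H](O)[C@H]4[C@H](C5(OCCO5)[C@@H](C)C[N+](=O)[O-])CCCCC2
F11 | step 17 | bis-nitro macrocyclic bis-cyclopentanone, cis at C9/C9a | O=C1CC[C@H]2[C@@H]1[C@H](C3(OCCO3)[C@@H](C)C[N+](=O)[O-])CCCCC[C@H]4CCC(=O)[C@H]4[C@H](C5(OCCO5)[C@@H](C)C[N+](=O)[O-])CCCCC2
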